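**Plan**

1. Numbering (clerodane type): ring A = C1–C2–C3=C4–C5–C10; ring B = C5–C6–C7–C8–C9–C10; ring C = C10–C1–C16=C13(furan)–C12(=O)–C11–C9; lactone = C4–C18(=O)–O–C19–C5; β is the face of H-10.
2. Enabling feature: C6 is homoallylic to C3=C4 and C2 carries the allylic oxygen, so C2(O)–C3=C4–C5–C6 is the footprint of an epoxide-triggered cyclopropylcarbinyl radical opening, and the C6 radical is 1,5 to C7. The retrosynthesis therefore re-closes C4–C6 (cyclopropane, a temporary ring), places an epoxide on C2–C3 and cuts C6–C7 to an aldehyde.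
3. Further cuts: acetate and C2 redox adjustment; C12–C13 (furan acylation, ring C); C6 (methylene from a sulfur ylide); C1–C2 and C5–C10 (pyranone cycloaddition, then loss of CO2, ring A); C8–C9 (Ireland–Claisen); C1 carbinol from an enone.
4. Forward: furan side chain (steps 1–6), ring A diene lactone (7, 8), cyclopropane [4.3.1]propellane (9), ring C (10–12), epoxide and aldehyde (13–15), ring B together with C2–OH and C3=C4 in one relay (16), then C2 oxidation, acetate and C2 reduction (17–19).
5. Stereochemistry: CBS reduction (C1 carbinol), chair Ireland–Claisen (C9, C8), E alkene plus facial bias of C9 in the cycloaddition (C1, C10), ylide attack anti to the C10 substituent (C5), chair radical cyclisation (C7), Luche reduction (C2).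

Key step: step 16

Assumption: in the CBS reduction of step 2 the 2-furyl group takes the place of the large aryl group; should the sense be reversed, the enantiomeric catalyst would be used to reach 5.

Step 1
Reactants: 1 tert-butyl(but-3-yn-1-yloxy)dimethylsilane; 2 furan-2-carbonyl chloride
Product: 4 (2E)-5-[(tert-butyldimethylsilyl)oxy]-1-(furan-2-yl)-3-methylpent-2-en-1-one, via alkenylalane 3 (not isolated)
Conditions: Me3Al, Cp2ZrCl2 (cat.), CH2Cl2, 0 °C to rt; then 2, Pd(PPh3)4 (cat.), THF, 0 °C
Reagents that add atoms: trimethylaluminium, C[Al](C)C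
Why: Negishi carboalumination adds methyl and aluminium syn across the terminal alkyne (methyl to the inner carbon), which fixes the E trisubstituted alkene, and the alkenylalane is acylated in situ by palladium-catalysed coupling with the acid chloride.

Step 2
Reactants: 4 (2E)-5-[(tert-butyldimethylsilyl)oxy]-1-(furan-2-yl)-3-methylpent-2-en-1-one
Product: 5 (1R,2E)-5-[(tert-butyldimethylsilyl)oxy]-1-(furan-2-yl)-3-methylpent-2-en-1-ol
Conditions: (S)-Me-CBS (10 mol %), BH3·SMe2, THF, −30 °C
Reagents that add atoms: none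
Why: Corey–Bakshi–Shibata reduction, in which the planar 2-furyl group should act as the large aryl-type substituent so that the (S)-catalyst gives the (R)-carbinol whose chirality is later passed to C9.

Step 3
Reactants: 5 (1R,2E)-5-[(tert-butyldimethylsilyl)oxy]-1-(furan-2-yl)-3-methylpent-2-en-1-ol
Product: 6 (1R,2E)-5-[(tert-butyldimethylsilyl)oxy]-1-(furan-2-yl)-3-methylpent-2-en-1-yl propanoate
Conditions: propanoyl chloride, pyridine, DMAP (cat.), CH2Cl2, 0 °C
Reagents that add atoms: propanoyl chloride, CCC(=O)Cl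
Why: DMAP-catalysed O-acylation of a secondary alcohol under basic conditions that spare the ionisable furyl allyl system.

Step 4
Reactants: 6 (1R,2E)-5-[(tert-butyldimethylsilyl)oxy]-1-(furan-2-yl)-3-methylpent-2-en-1-yl propanoate
Product: 9 (2S,3R,4E)-3-{2-[(tert-butyldimethylsilyl)oxy]ethyl}-5-(furan-2-yl)-2,3-dimethylpent-4-enoic acid, via Z silyl ketene acetal 7 (not isolated), via trimethylsilyl ester 8 (not isolated)
Conditions: LDA, THF/HMPA (4:1), −78 °C; Me3SiCl, −78 °C to rt; then 1 M HCl
Reagents that add atoms: none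
Why: Ireland–Claisen rearrangement: enolisation in THF/HMPA gives the Z silyl ketene acetal, and a chair transition state with the furyl group equatorial transfers the carbinol chirality to quaternary C9, sets C8 (2S,3R in the acid) and leaves the E alkene C10=C1.

Step 5
Reactants: 9 (2S,3R,4E)-3-{2-[(tert-butyldimethylsilyl)oxy]ethyl}-5-(furan-2-yl)-2,3-dimethylpent-4-enoic acid
Product: 10 (2S,3R,4E)-3-{2-[(tert-butyldimethylsilyl)oxy]ethyl}-5-(furan-2-yl)-2,3-dimethylpent-4-en-1-ol
Conditions: LiAlH4, Et2O, 0 °C
Reagents that add atoms: none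
Why: Hydride reduction of a carboxylic acid to the primary alcohol, which leaves the silyl ether, the furan and the alkene untouched.

Step 6
Reactants: 10 (2S,3R,4E)-3-{2-[(tert-butyldimethylsilyl)oxy]ethyl}-5-(furan-2-yl)-2,3-dimethylpent-4-en-1-ol
Product: 11 tert-butyldiphenylsilyl ether of 10 (the dienophile)
Conditions: t-BuPh2SiCl, imidazole, DMF, rt
Reagents that add atoms: tert-butyl(chloro)diphenylsilane, CC(C)(C)[Si](Cl)(c1ccccc1)c1ccccc1
Why: Imidazole-promoted silylation of the primary alcohol gives a silyl ether that will outlast the tert-butyldimethylsilyl ether on C12.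

Step 7
Reactants: 12 tetronic acid; 13 ethyl 3,3-diethoxypropanoate
Product: 14 2H-furo[3,4-b]pyran-2,5(7H)-dione
Conditions: conc. H2SO4, AcOH, 70 °C
Reagents that add atoms: none
Why: von Pechmann condensation, in which C3 of the enol attacks the masked formyl carbon and the enol oxygen closes onto the ester, fusing a 2-pyranone onto the butenolide.

Step 8
Reactants: 11 tert-butyldiphenylsilyl ether of 10; 14 2H-furo[3,4-b]pyran-2,5(7H)-dione
Product: 16 ring A diene lactone (4,5-dihydro-2-benzofuran-1(3H)-one with 1β-furyl and 10β-H), via bridged lactone cycloadduct 15 (not isolated)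
Conditions: toluene, BHT (cat.), 120 °C, sealed tube
Reagents that add atoms: none
Why: Inverse-electron-demand Diels–Alder reaction of the electron-poor 2-pyranone with the furan-conjugated alkene (nucleophilic C10 bonds to the lactone β-carbon C5) followed by cycloreversion with loss of CO2; suprafacial addition to the E alkene makes C1 and C10 trans, and the diene should approach anti to the CH(CH3)CH2O branch of C9 with the C9 methyl in the outside position of a staggered allylic model, which gives 10β-H.

Step 9
Reactants: 16 ring A diene lactone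
Product: 17 cyclopropane lactone (C4–C5–C6 ring on the β face; [4.3.1]propellane)
Conditions: Me3S(O)I, NaH, DMSO, rt
Reagents that add atoms: trimethylsulfoxonium iodide, C[S+](C)(C)=O.[I-]
Why: Corey–Chaykovsky cyclopropanation: the sulfoxonium ylide adds to C5, the β-carbon of the unsaturated lactone, from the face anti to the pseudoaxial C9 substituent on C10, and the lactone enolate closes the three-membered ring, which fixes quaternary C5 and brings in C6.

Step 10
Reactants: 17 cyclopropane lactone
Product: 18 primary alcohol (C12–OH)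
Conditions: HF·pyridine, pyridine, THF, 0 °C
Reagents that add atoms: none
Why: Fluoride-mediated desilylation cleaves the more labile primary tert-butyldimethylsilyl ether in the presence of the tert-butyldiphenylsilyl ether.

Step 11
Reactants: 18 primary alcohol
Product: 19 carboxylic acid (C12 as CO2H)
Conditions: TEMPO (cat.), PhI(OAc)2, MeCN/H2O, rt
Reagents that add atoms: water, O
Why: Nitroxyl-catalysed oxidation of a primary alcohol through the aldehyde hydrate to the acid under conditions mild enough for the furan and the vinylcyclopropane.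

Step 12
Reactants: 19 carboxylic acid
Product: 21 ring C ketone (furan-fused cycloheptanone closed), via mixed trifluoroacetic anhydride 20 (not isolated)
Conditions: (CF3CO)2O, CH2Cl2, 0 °C to rt
Reagents that add atoms: none
Why: Intramolecular Friedel–Crafts acylation through the mixed anhydride; the only furan position within reach is C13 (furan 3-position), so the seven-membered ring C closes and the furan becomes a deactivated vinylogous ester.

Step 13
Reactants: 21 ring C ketone
Product: 22 2α,3α-epoxide
Conditions: m-CPBA, NaHCO3, CH2Cl2, 0 °C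
Reagents that add atoms: 3-chloroperbenzoic acid, OOC(=O)c1cccc(Cl)c1
Why: Prilezhaev epoxidation of the only electron-rich alkene (C2=C3), expected from the α face opposite the furan on C1 and the C6 methylene, while the acylated furan is spared (the C2 configuration is reset in steps 17 and 19).

Step 14
Reactants: 22 2α,3α-epoxide
Product: 23 epoxy alcohol (C7H2OH)
Conditions: Bu4NF, AcOH, THF, rt
Reagents that add atoms: none
Why: Buffered fluoride desilylation of the tert-butyldiphenylsilyl ether, with acetic acid keeping the medium from opening the epoxide or enolising C1.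

Step 15
Reactants: 23 epoxy alcohol
Product: 24 epoxy aldehyde (C7HO)
Conditions: Dess–Martin periodinane, NaHCO3, CH2Cl2, rt
Reagents that add atoms: none
Why: Dess–Martin oxidation of the primary alcohol to the aldehyde under buffered conditions that preserve the epoxide and the α-stereocentre C8.

Step 16
Reactants: 24 epoxy aldehyde
Product: 25 2α,7β-diol (rings A, B, C and the lactone complete)
Conditions: Cp2TiCl2 (20 mol %), Mn, 2,4,6-collidine·HCl, THF, rt, slow addition of 24
Reagents that add atoms: none
Why: Proposed new method: Cp2TiCl (trivalent titanium, made from Cp2TiCl2 and Mn) opens the C2–C3 epoxide by electron transfer at the C3–O bond, the C3 cyclopropylcarbinyl radical cleaves the exocyclic C4–C6 bond that is aligned with its orbital inside ring A, giving the C3=C4 alkene conjugated to the lactone and a primary C6 radical, which adds to the titanium-activated C7 aldehyde, and the resulting alkoxy radical is reduced by a second trivalent titanium. The closest known reaction types are the titanocene-mediated reductive epoxide opening with fragmentation of an adjacent cyclopropane or cyclobutane (carene and pinene oxides) and the titanocene-mediated addition of epoxide-derived radicals to aldehydes; the three events have not been run as one relay on a propellane. Ring B closes in the 6-exo-trig mode onto C=O through a chair in which C5–C19 and C9–C20 are axial, so the aldehyde oxygen takes the equatorial β position and sets C7, while C2 keeps the epoxide configuration. The step needs epoxide opening at C3 and not C2 (C3 is the more hindered carbon and gives the cyclopropyl-stabilised radical), external and not ring-fusion cleavage of the cyclopropane (stereoelectronic control by ring A), and addition to the aldehyde in preference to the vinylogous-ester ketone C12; the low stationary concentration of trivalent titanium under catalytic turnover keeps the C6 radical from being reduced before it cyclises.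

Step 17
Reactants: 25 2α,7β-diol
Product: 26 2-ketone (ring A enone) with free 7β-OH
Conditions: MnO2, CH2Cl2, rt
Reagents that add atoms: none
Why: Allylic oxidation with MnO2 converts only the C2 alcohol into the enone, which tells it apart from the saturated C7 alcohol and leaves the now epimerisable C1 in its more stable equatorial-furan configuration.

Step 18
Reactants: 26 2-ketone with free 7β-OH
Product: 27 7β-acetoxy 2-ketone
Conditions: Ac2O, pyridine, DMAP (cat.), CH2Cl2, rt
Reagents that add atoms: acetic anhydride, CC(=O)OC(C)=O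
Why: DMAP-catalysed acetylation of the one remaining (equatorial C7) secondary alcohol.

Step 19
Reactants: 27 7β-acetoxy 2-ketone
Product: 28 target CNP0182929.2
Conditions: NaBH4, CeCl3·7H2O, MeOH, −78 °C
Reagents that add atoms: none
Why: Luche reduction: 1,2-selective hydride delivery to the enone carbonyl by axial attack should give the pseudo-equatorial 2α-alcohol, while the much less electrophilic ketone C12, the lactone and the acetate are left alone.

**Compound list**

1 | tert-butyl(but-3-yn-1-yloxy)dimethylsilane | C#CCCO[Si](C)(C)C(C)(C)C | starting material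
2 | furan-2-carbonyl chloride | O=C(Cl)c1ccco1 | starting material
3 | (E)-{4-[(tert-butyldimethylsilyl)oxy]-2-methylbut-1-en-1-yl}dimethylalane | C[Al](C)/C=C(\C)CCO[Si](C)(C)C(C)(C)C | intermediate
4 | (2E)-5-[(tert-butyldimethylsilyl)oxy]-1-(furan-2-yl)-3-methylpent-2-en-1-one | O=C(/C=C(\C)CCO[Si](C)(C)C(C)(C)C)c1ccco1 | intermediate
5 | (1R,2E)-5-[(tert-butyldimethylsilyl)oxy]-1-(furan-2-yl)-3-methylpent-2-en-1-ol | O[C@H](/C=C(\C)CCO[Si](C)(C)C(C)(C)C)c1ccco1 | intermediate
6 | (1R,2E)-5-[(tert-butyldimethylsilyl)oxy]-1-(furan-2-yl)-3-methylpent-2-en-1-yl propanoate | CCC(=O)O[C@H](/C=C(\C)CCO[Si](C)(C)C(C)(C)C)c1ccco1 | intermediate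
7 | Z trimethylsilyl ketene acetal of 6 (methyl cis to OSiMe3) | C/C=C(\O[Si](C)(C)C)O[C@H](/C=C(\C)CCO[Si](C)(C)C(C)(C)C)c1ccco1 | intermediate
8 | trimethylsilyl ester of acid 9 | C[Si](C)(C)OC(=O)[C@@H](C)[C@](C)(CCO[Si](C)(C)C(C)(C)C)/C=C/c1ccco1 | intermediate
9 | (2S,3R,4E)-3-{2-[(tert-butyldimethylsilyl)oxy]ethyl}-5-(furan-2-yl)-2,3-dimethylpent-4-enoic acid | OC(=O)[C@@H](C)[C@](C)(CCO[Si](C)(C)C(C)(C)C)/C=C/c1ccco1 | intermediate
10 | (2S,3R,4E)-3-{2-[(tert-butyldimethylsilyl)oxy]ethyl}-5-(furan-2-yl)-2,3-dimethylpent-4-en-1-ol | OC[C@@H](C)[C@](C)(CCO[Si](C)(C)C(C)(C)C)/C=C/c1ccco1 | intermediate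
11 | tert-butyldiphenylsilyl ether of 10 (O-1 silylated; 2S,3R,4E) | CC(C)(C)[Si](OC[C@@H](C)[C@](C)(CCO[Si](C)(C)C(C)(C)C)/C=C/c1ccco1)(c1ccccc1)c1ccccc1 | intermediate
12 | tetronic acid (4-hydroxyfuran-2(5H)-one) | OC1=CC(=O)OC1 | starting material
13 | ethyl 3,3-diethoxypropanoate | CCOC(=O)CC(OCC)OCC | starting material
14 | 2H-furo[3,4-b]pyran-2,5(7H)-dione | O=C1C=CC2=C(O1)COC2=O | intermediate
15 | bridged cycloadduct of 11 and 14: 2-oxabicyclo[2.2.2]octenone carrying the fused γ-lactone; C1/C10 trans as in 16; bridgehead orientation (endo or exo) left open | O=C1OC23COC(=O)C2=CC1[C@@H](c1ccco1)[C@@H]3[C@@](C)(CCO[Si](C)(C)C(C)(C)C)[C@H](C)CO[Si](c1ccccc1)(c1ccccc1)C(C)(C)C | intermediate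
16 | 4-{(2S,3R)-1-[(tert-butyldiphenylsilyl)oxy]-5-[(tert-butyldimethylsilyl)oxy]-2,3-dimethylpentan-3-yl}-5-(furan-2-yl)-4,5-dihydro-2-benzofuran-1(3H)-one; H-4 and H-5 trans (10β-H and 1β-furyl in target numbering) | CC(C)(C)[Si](OC[C@@H](C)[C@](C)(CCO[Si](C)(C)C(C)(C)C)[C@H]1[C@H](c2ccco2)C=CC2=C1COC2=O)(c1ccccc1)c1ccccc1 | intermediate
17 | cyclopropane lactone from 16: CH2 (C6) added across C4=C5 on the β face (cis to H-10); C2=C3 retained; lactone on the α face | CC(C)(C)[Si](OC[C@@H](C)[C@](C)(CCO[Si](C)(C)C(C)(C)C)[C@H]1[C@H](c2ccco2)C=C[C@]23C[C@]12COC3=O)(c1ccccc1)c1ccccc1 | intermediate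
18 | primary alcohol from 17 (CH2CH2OH on C9) | CC(C)(C)[Si](OC[C@@H](C)[C@](C)(CCO)[C@H]1[C@H](c2ccco2)C=C[C@]23C[C@]12COC3=O)(c1ccccc1)c1ccccc1 | intermediate
19 | carboxylic acid from 18 (CH2CO2H on C9) | CC(C)(C)[Si](OC[C@@H](C)[C@](C)(CC(=O)O)[C@H]1[C@H](c2ccco2)C=C[C@]23C[C@]12COC3=O)(c1ccccc1)c1ccccc1 | intermediate
20 | mixed anhydride of 19 and trifluoroacetic acid | CC(C)(C)[Si](OC[C@@H](C)[C@](C)(CC(=O)OC(=O)C(F)(F)F)[C@H]1[C@H](c2ccco2)C=C[C@]23C[C@]12COC3=O)(c1ccccc1)c1ccccc1 | intermediate
21 | ring C ketone: furan C13 acylated by C12; ring A alkene C2=C3, cyclopropane lactone and C7H2OSi(t-Bu)Ph2 in place | CC(C)(C)[Si](OC[C@@H](C)[C@]1(C)CC(=O)c2ccoc2[C@@H]2C=C[C@]34C[C@]3(COC4=O)[C@@H]12)(c1ccccc1)c1ccccc1 | intermediate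
22 | 2α,3α-epoxide of 21 | CC(C)(C)[Si](OC[C@@H](C)[C@]1(C)CC(=O)c2ccoc2[C@@H]2[C@H]3O[C@H]3[C@]34C[C@]3(COC4=O)[C@@H]12)(c1ccccc1)c1ccccc1 | intermediate
23 | epoxy alcohol (C7H2OH) | OC[C@@H](C)[C@]1(C)CC(=O)c2ccoc2[C@@H]2[C@H]3O[C@H]3[C@]34C[C@]3(COC4=O)[C@@H]12 | intermediate
24 | epoxy aldehyde (C7HO; 8S) | O=C[C@@H](C)[C@]1(C)CC(=O)c2ccoc2[C@@H]2[C@H]3O[C@H]3[C@]34C[C@]3(COC4=O)[C@@H]12 | intermediate
25 | 2α,7β-diol (the target without its acetyl group) | O[C@H]1C[C@@]23COC(=O)C2=C[C@H](O)[C@H]2c4occc4C(=O)C[C@@](C)([C@@H]1C)[C@@H]23 | intermediate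
26 | 2-ketone (ring A enone) with free 7β-OH | O[C@H]1C[C@@]23COC(=O)C2=CC(=O)[C@H]2c4occc4C(=O)C[C@@](C)([C@@H]1C)[C@@H]23 | intermediate
27 | 7β-acetate of 26 | CC(=O)O[C@H]1C[C@@]23COC(=O)C2=CC(=O)[C@H]2c4occc4C(=O)C[C@@](C)([C@@H]1C)[C@@H]23 | intermediate
28 | CNP0182929.2 (7β-acetoxy, 2α-hydroxy) | CC(=O)O[C@H]1C[C@@]23COC(=O)C2=C[C@H](O)[C@H]2c4occc4C(=O)C[C@@](C)([C@@H]1C)[C@@H]23 | target

**Step count and risks**

Total steps: 19. Longest linear sequence: 18 (steps 1–6 and 8–19; step 7 is a one-step branch).

Step 16 (Proposed new method). What may go wrong: electron transfer may open the epoxide at C2 instead of C3, the C6 radical may be reduced or re-close before it reaches the aldehyde, or it may add to the C12 ketone. The fallback uses known reaction types and sets out from ketone 21. Me3SiI (CH2Cl2, 0 °C; then DBU) opens the lactone-activated cyclopropane at C6 by homoconjugate addition and gives the iodomethyl lactone F1 with the C3=C4 double bond. Bu4NF/AcOH gives alcohol F2, and Dess–Martin oxidation gives iodo aldehyde F3. Bu3SnH/AIBN (benzene, 80 °C, slow addition) closes ring B by 6-exo radical addition to the aldehyde and gives the 2-deoxy alcohol F4. Ac2O/pyridine gives acetate F5, and allylic oxidation at C2 (CrO3, 3,5-dimethylpyrazole, CH2Cl2, −20 °C) returns to the route at 27.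

Step 8. What may go wrong: the bimolecular cycloaddition may be too slow at an alkene flanked by a quaternary carbon, facial selectivity with respect to C9 may be poor, or the vinylfuran may react as a diene. The fallback makes the cycloaddition intramolecular and sets out from acid 9. Alkylation of its carboxylate (K2CO3, DMF) with methyl 6-(bromomethyl)-2-oxo-2H-pyran-5-carboxylate gives pyranone ester F6. Heating (toluene, 110 °C) gives, by intramolecular Diels–Alder reaction and loss of CO2, the seven-membered lactone diene ester F7. LiBH4 (THF, 0 °C) reduces the saturated lactone, and the freed C19 alcohol closes onto the methyl ester (PPTS) to give hydroxy butenolide F8. Silylation (t-BuPh2SiCl, imidazole) returns to the route at 16.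

Step 9. What may go wrong: conjugate addition of the ylide to the fully substituted C5 may be too slow, or the ylide may attack the lactone carbonyl. The fallback sets out from 16. 1,3-Dipolar cycloaddition of diazomethane (Et2O, 0 °C) across C4=C5 gives pyrazoline F9, and photolysis (hν, benzophenone, benzene) with loss of N2 returns to the route at 17.

Further compounds
F1 | step 16 | iodomethyl lactone: C5–CH2I, C3=C4 conjugated lactone, C2H2, ring C ketone, C7H2OSi(t-Bu)Ph2 | CC(C)(C)[Si](OC[C@@H](C)[C@]1(C)CC(=O)c2ccoc2[C@@H]2CC=C3C(=O)OC[C@@]3(CI)[C@@H]12)(c1ccccc1)c1ccccc1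
F2 | step 16 | alcohol from F1 (C7H2OH) | OC[C@@H](C)[C@]1(C)CC(=O)c2ccoc2[C@@H]2CC=C3C(=O)OC[C@@]3(CI)[C@@H]12
F3 | step 16 | iodo aldehyde (C7HO) | O=C[C@@H](C)[C@]1(C)CC(=O)c2ccoc2[C@@H]2CC=C3C(=O)OC[C@@]3(CI)[C@@H]12
F4 | step 16 | 2-deoxy 7β-alcohol (ring B closed) | O[C@H]1C[C@@]23COC(=O)C2=CC[C@H]2c4occc4C(=O)C[C@@](C)([C@@H]1C)[C@@H]23
F5 | step 16 | 2-deoxy 7β-acetate | CC(=O)O[C@H]1C[C@@]23COC(=O)C2=CC[C@H]2c4occc4C(=O)C[C@@](C)([C@@H]1C)[C@@H]23
F6 | step 8 | [5-(methoxycarbonyl)-2-oxo-2H-pyran-6-yl]methyl ester of acid 9 | COC(=O)C1=C(COC(=O)[C@@H](C)[C@](C)(CCO[Si](C)(C)C(C)(C)C)/C=C/c2ccco2)OC(=O)C=C1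
F7 | step 8 | cyclohexadiene methyl ester fused to the seven-membered lactone C7(=O)–O–C19; 1β-furyl, 10β-H | COC(=O)C1=C2COC(=O)[C@@H](C)[C@](C)(CCO[Si](C)(C)C(C)(C)C)[C@H]2[C@H](c2ccco2)C=C1
F8 | step 8 | hydroxy butenolide: 16 with free C7H2OH | OC[C@@H](C)[C@](C)(CCO[Si](C)(C)C(C)(C)C)[C@H]1[C@H](c2ccco2)C=CC2=C1COC2=O
F9 | step 9 | 1-pyrazoline from 16: C4–N=N–CH2–C5 on the β face | CC(C)(C)[Si](OC[C@@H](C)[C@](C)(CCO[Si](C)(C)C(C)(C)C)[C@H]1[C@H](c2ccco2)C=C[C@]23N=NC[C@]12COC3=O)(c1ccccc1)c1ccccc1
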